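Ash holds less scavenger than maple, 0.60 mM against 0.90 mM, and is otherwise charged alike. What does that difference leave in the flask?

| flask | starting complex | incoming ligand | leaving ligand | scavenger | remark | time |
|---|---|---|---|---|---|---|
| ash | 0.50 mM | 1 mM | 0.25 mM | 0.60 mM | the very flask that is asked about, followed so far |  |
| maple | 0.50 mM | 1 mM | 0.25 mM | 0.90 mM | run made earlier |  |
| flask | 0.50 mM | 1.00 mM | 0.250 mM | 0.600 mM |  | 2.5 min |

- ash (time / s: starting complex / %, complex with two exchanged / %): 10.0: 5.7, 51.5; 12.0: 5.6, 51.8; 30.0: 3.1, 51.0
- maple (time / min: starting complex / %, complex with two exchanged / %): 0.333: 3.7, 51.6; 0.833: 2.7, 51.2; 1.50: 1.4, 51.2; 2.50: 1.2, 51.5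

(each reading ± 0.3 percentage points)

- in percentages every species weighs as the starting complex in it: one side product counts as two
- for leaving ligand the idle adduct is counted in
- on the list of suspects stand: complex with two exchanged + incoming ligand -> leaving ligand + complex with three exchanged; starting complex -> decomposition product; complex with one exchanged + incoming ligand -> leaving ligand + complex with two exchanged; starting complex + complex with one exchanged -> side product; starting complex + incoming ligand -> leaving ligand + complex with one exchanged; leaving ligand + incoming ligand <-> idle adduct; scavenger + leaving ligand -> scavenged by-product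
- the earlier runs do not show how much of incoming ligand is bound; that part of a forecast is a guess

- part of the starting complex that has reacted at 2.5 min
- share of the unused incoming ligand that is free and not bound as idle adduct, at 2.5 min

Call the two answers c, the part reacted, and fr, the free share.

One chemist keeps 0.05 to 0.1 mM of incoming ligand unused in ash. He expects about 0.5 to 0.6 mM of leaving ligand to bind it, so ash's slow tail should run no faster than maple's, with 1.5 % of starting complex left.

I hold a balance view. Ash's complex with two exchanged reads 51.5 % at 10.0 s and 51.0 % at 30.0 s, and maple's reads 51.6 % at 0.333 min and 51.5 % at 2.50 min. It is a suspect for reaction with incoming ligand, yet these readings stay close together, so I count that ligand as used in ash. Each unit used releases one leaving ligand, and scavenger is the limiting reagent of the capture. Ash therefore keeps 0.650 mM, the surplus S: leaving ligand charged plus released, minus scavenger charged. If binding stands at equilibrium, any trace of unused ligand in ash divides as fr = 1/(1 + K·S), with K the binding constant of the idle adduct. The runs do not show K, so I leave fr open.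

Maple's starting complex still falls to 1.2 % at 2.50 min. Ash's 3.1 % at 30.0 s lies between maple's 3.7 % at 0.333 min and 2.7 % at 0.833 min, so I take maple's tail for ash: c about 98.8 %.

The forecast, the first chemist's, gives c 98.5 % (97.4 % to 99.3 %), on the ground “That ties up more incoming ligand”, and fr 45 % (12 % to 85 %), which it calls largely a guess.

The simulation of ash gives c 98.8 % and fr 38.1 %.

    complex with two exchanged + incoming ligand → leaving ligand + complex with three exchanged (k = 460 M⁻¹ s⁻¹)
    starting complex → decomposition product (k = 4.60 × 10⁻⁵ s⁻¹)
    complex with one exchanged + incoming ligand → leaving ligand + complex with two exchanged (k = 2000 M⁻¹ s⁻¹)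
    starting complex + complex with one exchanged → side product (k = 200 M⁻¹ s⁻¹)
    starting complex + incoming ligand → leaving ligand + complex with one exchanged (k = 1700 M⁻¹ s⁻¹)
    leaving ligand + incoming ligand ⇌ idle adduct, settled at all times (K = 2500 M⁻¹)
    scavenger + leaving ligand → scavenged by-product (k = 7800 M⁻¹ s⁻¹)

At 2.50 min ash holds incoming ligand at 0 % and leaving ligand at 260 % of its charge, or 0.650 mM, and S with K = 2500 M⁻¹ gives fr 38.1 %. Binding has its region early: at 0.250 min ash holds 0.0252 mM of idle adduct, against 4.85 × 10⁻⁷ mM at 2.50 min. A neighbour of ash, charged with 0.40 mM of incoming ligand, has S = 0.0500 mM, so the rule gives 88.9 %. It ends with fr 88.9 %, leaving ligand at 20.0 % of its charge and starting complex at 11.6 %.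

The data come from a simulation with constants of no real substance.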